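The route cuts the two acyl C–O bonds that join the carbonyls on ring carbons C1 and C2 to the danshensu oxygens. The ring substituents point up, down, down, up (C1/C4 cis, C2/C3 cis, C1/C2 trans). This is the pattern of the meso maleic anhydride photodimer, whose five-membered anhydride rings span C1–C4 and C2–C3. One alkaloid-guided operation opens both anhydrides with protected (R)-danshensu at the two carbonyls related by the twofold axis. It installs both esters and fixes the absolute configuration of C1–C4. The remaining carboxyl carbons on C3 and C4 become the ipso carbons of the catechol rings, so no bond to a ring carbon is broken.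

Key step: step 4

Ring convention: the cyclobutane is drawn flat and numbered C1 to C4 clockwise. Substituents on C1 and C4 point up and those on C2 and C3 point down. The danshensu esters sit on C1 and C2. In the target the ring is (1R,2R,3R,4R) and both side-chain carbinol carbons are (R).

Assumption: quinidine is written as the matched alkaloid. The sense of induction known for primary alcohols cannot be carried over safely to a chiral secondary alcohol. Quinine is therefore run in parallel on pilot scale and takes its place, with nothing else changed, if it proves to be the matched partner.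

Protecting-group remark: the tert-butyl ester and aryl TBS ethers are kept because no later step uses carbonate, methanol or free alkoxide. They are removed in one flask at the end.

Step 1
Reactants: 1 (R)-danshensu
Product: 2 tert-butyl (2R)-3-(3,4-dihydroxyphenyl)-2-hydroxypropanoate
Conditions: t-BuOC(=NH)CCl3 (2.5 equiv), THF–cyclohexane, rt, argon
Reagents that add atoms: tert-butyl 2,2,2-trichloroacetimidate, CC(C)(C)OC(=N)C(Cl)(Cl)Cl
Why: Imidate esterification, in which only the carboxylic acid is acidic enough to protonate the trichloroacetimidate, so the tert-butyl group goes to the carboxylate while the secondary alcohol, the phenols and the (R) centre stay untouched.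

Step 2
Reactants: 2 tert-butyl (R)-danshensu ester
Product: 3 tert-butyl (2R)-3-[3,4-bis(tert-butyldimethylsilyloxy)phenyl]-2-hydroxypropanoate
Conditions: TBSCl (2.1 equiv), imidazole, DMF, 0 °C
Reagents that add atoms: tert-butyldimethylsilyl chloride, CC(C)(C)[Si](C)(C)Cl
Why: Chemoselective O-silylation, in which the two acidic, unhindered phenols react much faster than the secondary hydroxyl group deactivated by the adjacent ester, so two equivalents of TBSCl should leave the nucleophilic OH free.

Step 3
Reactants: 4 2,3-butanedione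
Product: 5 2,3-bis(tert-butyldimethylsilyloxy)buta-1,3-diene
Conditions: TBSOTf (2.2 equiv), Et3N, CH2Cl2, 0 °C → rt
Reagents that add atoms: tert-butyldimethylsilyl triflate, CC(C)(C)[Si](C)(C)OS(=O)(=O)C(F)(F)F
Why: Twofold soft enolisation and O-silylation of an α-diketone with silyl triflate and amine gives the 2,3-bis(silyloxy)diene, and TBS is preferred to TMS so that the derived enol and aryl ethers withstand filtration and oxidation later.

Step 4
Reactants: 6 cis,trans,cis-cyclobutane-1,2,3,4-tetracarboxylic 1,4:2,3-dianhydride (meso); 3 protected (R)-danshensu alcohol (two molecules incorporated)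
Product: 8 twofold-symmetric C1/C2 bis(danshensu) diester C3/C4 diacid (1R,2R,3R,4R), via mono-opened anhydride acid 7 (not isolated)
Conditions: quinidine (2.4 equiv), 3 (2.3 equiv), finely ground vacuum-dried 6, toluene–THF (3:1), −20 °C, several days; cold aq. KHSO4 wash; chromatography
Reagents that add atoms: none
Why: Proposed new method: the quinuclidine nitrogen of the alkaloid acts as a general base on the hydroxyl group of 3, whose acidity is raised by the neighbouring ester, while the alkaloid hydroxyl hydrogen-bonds one anhydride carbonyl, so the alcohol adds there and the tetrahedral intermediate collapses to an ester and an ammonium carboxylate. The closest known reaction type is the cinchona-alkaloid-mediated enantioselective alcoholysis of meso cyclic anhydrides, cyclobutane-fused ones included, with methanol or benzyl alcohol; new here are the secondary chiral α-hydroxy ester as nucleophile and the twofold opening of a dianhydride. No ring is closed: two five-membered anhydride rings are opened and two acyl C–O bonds are formed. The relative configuration of C1 to C4 is carried over unchanged from 6, and their absolute configuration is decided solely by which carbonyl of each enantiotopic pair is attacked, which the pairing of alkaloid and (R)-alcohol controls. Since the carbonyls on C1 and C2 are exchanged by the twofold axis of 6, the preference of the first opening (to 7) recurs in the second, where the new C1 ester lies on the ring face opposite to the remaining anhydride and should disturb it little. The selectivity needed is site selectivity among four carbonyls, and because the nucleophile is a single enantiomer every mis-opening (C3/C4 diester or C1/C3 diester) is a diastereomer or constitutional isomer of 8 that chromatography or crystallisation can remove, so the enantiopurity of 8 does not depend on the level of induction.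

Step 5
Reactants: 8 diester diacid
Product: 9 C3/C4 bis(S-ethyl thioester) of 8 (ring arrangement unchanged)
Conditions: EtSH, DCC, DMAP (cat.), CH2Cl2, 0 °C → rt
Reagents that add atoms: ethanethiol, CCS
Why: Steglich-type carbodiimide thioesterification under near-neutral conditions, in which the trans-disposed acids cannot close to a strained trans-fused anhydride and the soft thiol captures each activated acyl group before C3 or C4 can epimerise.

Step 6
Reactants: 9 bis(thioester)
Product: 10 C3/C4 dialdehyde (3,4-diformyl compound, ring arrangement unchanged)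
Conditions: Et3SiH, Pd/C (10 wt %), acetone, rt; used without long storage
Reagents that add atoms: none
Why: Fukuyama reduction, in which zerovalent palladium inserts into the C–S bond and the silane delivers hydride under neutral conditions, so reduction stops at the aldehyde and the esters, aryl silyl ethers and the centres C3 and C4 are left alone.

Step 7
Reactants: 10 dialdehyde
Product: 11 C3/C4 dialkyne (3,4-diethynyl compound, ring arrangement unchanged)
Conditions: (MeO)2P(O)CHN2 (2.6 equiv), KOtBu (2.5 equiv), THF, −78 °C (anion preformed); then 10, −78 °C → 0 °C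
Reagents that add atoms: dimethyl (diazomethyl)phosphonate, COP(=O)(OC)C=[N+]=[N-]
Why: Seyferth–Gilbert homologation, in which the preformed weakly basic phosphonate anion adds to each formyl group at low temperature and phosphate elimination, loss of N2 and a 1,2-hydride shift give the terminal alkyne, with no methanol, carbonate or free tert-butoxide present to cleave aryl silyl ethers, transesterify the activated esters or enolise the strained cyclobutane aldehydes.

Step 8
Reactants: 11 dialkyne; 5 bis(silyloxy)diene (two molecules incorporated)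
Product: 12 C3/C4 bis[4,5-bis(tert-butyldimethylsilyloxy)cyclohexa-1,4-dien-1-yl] compound
Conditions: 5 (4 equiv), CoBr2(dppe) (20 mol %), Zn powder (40 mol %), ZnI2 (40 mol %), CH2Cl2, rt; filtration through a short silica pad
Reagents that add atoms: none
Why: Cobalt-catalysed neutral Diels–Alder reaction, in which the monovalent cobalt species formed from CoBr2(dppe) and Zn couples an unactivated terminal alkyne with a 1,3-diene to a 1,4-cyclohexadiene at room temperature, silyloxy dienes being accepted substrates, the symmetrical diene removing any regiochemical question and no stereocentre being formed or touched.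

Step 9
Reactants: 12 bis(cyclohexadiene)
Product: 13 fully protected target (C3/C4 bis[3,4-bis(tert-butyldimethylsilyloxy)phenyl], danshensu parts as in 8)
Conditions: DDQ (2.1 equiv), toluene, 0 °C → rt; filtration, chromatography
Reagents that add atoms: none
Why: DDQ dehydrogenation, in which hydride abstraction from a doubly allylic CH2 followed by proton loss aromatises each 1,4-cyclohexadiene far faster than DDQ attacks benzylic C–H bonds, placing the two silyloxy groups meta and para to the cyclobutane.

Step 10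
Reactants: 13 fully protected target
Product: 15 target CNP0163929.1, via octasilyl diacid 14 (not isolated)
Conditions: TFA–CH2Cl2 (1:1), 0 °C → rt, argon; concentrate; then Et3N·3HF, MeCN–THF, rt, argon; EtOAc/dilute HCl work-up, C18 chromatography
Reagents that add atoms: none
Why: Acidolysis of the tert-butyl esters with loss of isobutene, followed by fluoride-driven Si–O cleavage in a mildly acidic medium, keeps the catechols protonated and so protected from air oxidation, and neither reagent attacks the two remaining ester linkages or any stereocentre, early partial loss of silyl groups being harmless.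

Compound list
1 | (R)-danshensu, (2R)-3-(3,4-dihydroxyphenyl)-2-hydroxypropanoic acid | O[C@H](Cc1ccc(O)c(O)c1)C(=O)O | starting material
2 | tert-butyl (2R)-3-(3,4-dihydroxyphenyl)-2-hydroxypropanoate | O[C@H](Cc1ccc(O)c(O)c1)C(=O)OC(C)(C)C | intermediate
3 | tert-butyl (2R)-3-[3,4-bis(tert-butyldimethylsilyloxy)phenyl]-2-hydroxypropanoate | O[C@H](Cc1ccc(O[Si](C)(C)C(C)(C)C)c(O[Si](C)(C)C(C)(C)C)c1)C(=O)OC(C)(C)C | intermediate
4 | 2,3-butanedione | CC(=O)C(C)=O | starting material
5 | 2,3-bis(tert-butyldimethylsilyloxy)buta-1,3-diene | C=C(O[Si](C)(C)C(C)(C)C)C(=C)O[Si](C)(C)C(C)(C)C | intermediate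
6 | cis,trans,cis-cyclobutane-1,2,3,4-tetracarboxylic 1,4:2,3-dianhydride (meso) | O=C2[C@H]1[C@H](C3=O)[C@H](C(=O)O3)[C@H]1C(=O)O2 | starting material
7 | mono-opened anhydride acid (danshensu ester on C1, free acid on C4, C2–C3 anhydride intact) | O=C(O[C@H](Cc1ccc(O[Si](C)(C)C(C)(C)C)c(O[Si](C)(C)C(C)(C)C)c1)C(=O)OC(C)(C)C)[C@H]1[C@H](C3=O)[C@H](C(=O)O3)[C@H]1C(=O)O | intermediate
8 | (1R,2R,3R,4R)-cyclobutane-1,2,3,4-tetracarboxylic acid esterified at the C1 and C2 carboxyls with 3, free acids on C3 and C4 | O=C(O[C@H](Cc1ccc(O[Si](C)(C)C(C)(C)C)c(O[Si](C)(C)C(C)(C)C)c1)C(=O)OC(C)(C)C)[C@H]1[C@H](C(=O)O[C@H](Cc2ccc(O[Si](C)(C)C(C)(C)C)c(O[Si](C)(C)C(C)(C)C)c2)C(=O)OC(C)(C)C)[C@H](C(=O)O)[C@H]1C(=O)O | intermediate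
9 | C3/C4 bis(S-ethyl thioester) of 8 | O=C(O[C@H](Cc1ccc(O[Si](C)(C)C(C)(C)C)c(O[Si](C)(C)C(C)(C)C)c1)C(=O)OC(C)(C)C)[C@H]1[C@H](C(=O)O[C@H](Cc2ccc(O[Si](C)(C)C(C)(C)C)c(O[Si](C)(C)C(C)(C)C)c2)C(=O)OC(C)(C)C)[C@H](C(=O)SCC)[C@H]1C(=O)SCC | intermediate
10 | C3/C4 dialdehyde | O=C(O[C@H](Cc1ccc(O[Si](C)(C)C(C)(C)C)c(O[Si](C)(C)C(C)(C)C)c1)C(=O)OC(C)(C)C)[C@H]1[C@H](C(=O)O[C@H](Cc2ccc(O[Si](C)(C)C(C)(C)C)c(O[Si](C)(C)C(C)(C)C)c2)C(=O)OC(C)(C)C)[C@H](C=O)[C@H]1C=O | intermediate
11 | C3/C4 dialkyne | O=C(O[C@H](Cc1ccc(O[Si](C)(C)C(C)(C)C)c(O[Si](C)(C)C(C)(C)C)c1)C(=O)OC(C)(C)C)[C@H]1[C@H](C(=O)O[C@H](Cc2ccc(O[Si](C)(C)C(C)(C)C)c(O[Si](C)(C)C(C)(C)C)c2)C(=O)OC(C)(C)C)[C@H](C#C)[C@H]1C#C | intermediate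
12 | C3/C4 bis[4,5-bis(tert-butyldimethylsilyloxy)cyclohexa-1,4-dien-1-yl] compound | O=C(O[C@H](Cc1ccc(O[Si](C)(C)C(C)(C)C)c(O[Si](C)(C)C(C)(C)C)c1)C(=O)OC(C)(C)C)[C@H]1[C@H](C(=O)O[C@H](Cc2ccc(O[Si](C)(C)C(C)(C)C)c(O[Si](C)(C)C(C)(C)C)c2)C(=O)OC(C)(C)C)[C@H](C2=CCC(O[Si](C)(C)C(C)(C)C)=C(O[Si](C)(C)C(C)(C)C)C2)[C@H]1C1=CCC(O[Si](C)(C)C(C)(C)C)=C(O[Si](C)(C)C(C)(C)C)C1 | intermediate
13 | fully protected target (eight aryl TBS ethers, two tert-butyl esters) | O=C(O[C@H](Cc1ccc(O[Si](C)(C)C(C)(C)C)c(O[Si](C)(C)C(C)(C)C)c1)C(=O)OC(C)(C)C)[C@H]1[C@H](C(=O)O[C@H](Cc2ccc(O[Si](C)(C)C(C)(C)C)c(O[Si](C)(C)C(C)(C)C)c2)C(=O)OC(C)(C)C)[C@H](c2ccc(O[Si](C)(C)C(C)(C)C)c(O[Si](C)(C)C(C)(C)C)c2)[C@H]1c1ccc(O[Si](C)(C)C(C)(C)C)c(O[Si](C)(C)C(C)(C)C)c1 | intermediate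
14 | octasilyl diacid | O=C(O[C@H](Cc1ccc(O[Si](C)(C)C(C)(C)C)c(O[Si](C)(C)C(C)(C)C)c1)C(=O)O)[C@H]1[C@H](C(=O)O[C@H](Cc2ccc(O[Si](C)(C)C(C)(C)C)c(O[Si](C)(C)C(C)(C)C)c2)C(=O)O)[C@H](c2ccc(O[Si](C)(C)C(C)(C)C)c(O[Si](C)(C)C(C)(C)C)c2)[C@H]1c1ccc(O[Si](C)(C)C(C)(C)C)c(O[Si](C)(C)C(C)(C)C)c1 | intermediate
15 | CNP0163929.1, bis[(1R)-1-carboxy-2-(3,4-dihydroxyphenyl)ethyl] (1R,2R,3R,4R)-3,4-bis(3,4-dihydroxyphenyl)cyclobutane-1,2-dicarboxylate | O=C(O[C@H](Cc1ccc(O)c(O)c1)C(=O)O)[C@H]1[C@H](C(=O)O[C@H](Cc2ccc(O)c(O)c2)C(=O)O)[C@H](c2ccc(O)c(O)c2)[C@H]1c1ccc(O)c(O)c1 | target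

Total step count: 10. Longest linear sequence: 9 (steps 1, 2, 4 to 10, from (R)-danshensu).

Steps most likely to fail

Step 4.
- What may go wrong: the hindered secondary alcohol may add too slowly to the sparingly soluble dianhydride. The alkaloid's own hydroxyl group may be acylated in competition. Site selectivity may be poor in the first or second opening.
- Fallback (known chemistry only): it sets out from 6. The established alkaloid-mediated opening with benzyl alcohol, a primary alcohol, is used in toluene–THF at low temperature. Quinine or quinidine is chosen by the known sense so that the benzyl esters land on the C3 and C4 carbonyls. This should give the twofold-symmetric 3,4-dibenzyl ester 1,2-diacid F1.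
- Steglich esterification of both acids with 3 (DCC, DMAP, CH2Cl2) gives the mixed tetraester F2. At this stage material from the minor ring enantiomer is a separable diastereomer.
- Hydrogenolysis (H2, Pd/C, EtOAc) removes the benzyl esters and the sequence comes back to the route at 8.

Step 8.
- What may go wrong: the twofold cycloaddition may be slow or incomplete because the doubly silyloxylated diene binds poorly to cobalt in its s-cis form. ZnI2 may desilylate the diene. Alkyne cyclotrimerisation may then take over.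
- Fallback: it sets out from 11. The same catalyst is used with commercial 2-(trimethylsilyloxy)buta-1,3-diene, a diene class established for this catalysis. This gives the bis[4-(trimethylsilyloxy)cyclohexa-1,4-dienyl] compound F3.
- DDQ gives the bis[4-(trimethylsilyloxy)phenyl] compound F4. Dilute citric acid in aqueous THF then frees the bis(4-hydroxyphenyl) compound F5 without touching the aryl TBS ethers.
- The second oxygen is installed by ortho-oxygenation of the phenols with IBX (DMF, rt) to the bis(o-quinone) F6. Aqueous Na2S2O4 reduces F6 in the same flask to the bis(catechol) F7.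
- A meta-oriented cycloadduct would converge on the same catechol, because IBX oxygenates the less hindered ortho position.
- TBSCl and imidazole bring the material back to the route at 13.

Step 7.
- What may go wrong: C3 or C4 may epimerise through enolisation of the formyl groups. The intermediate alkoxide may attack the neighbouring cis ester, which is lactonisation with loss of danshensu, before phosphate elimination occurs.
- Fallback: it sets out from 10. Stork–Zhao olefination with Ph3P=CHI removes each carbonyl by a concerted Wittig cycloaddition without a free alkoxide. The ylide is made from [Ph3PCH2I]I and a slight deficit of NaN(SiMe3)2 in THF–DMPU at −78 °C. This gives the bis[(Z)-2-iodoethenyl] compound F8, in which C3–H and C4–H are no longer acidic.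
- Anti elimination of HI with Bu4NF in THF forms both alkynes. It also strips the four aryl silyl ethers, giving the dialkyne tetraphenol F9.
- F9 is resilylated in the same flask (TBSCl, imidazole) and comes back to the route at 11.

Further compounds
F1 | step 4 | (1S,2S,3S,4S)-arranged cyclobutanetetracarboxylic acid 3,4-dibenzyl ester 1,2-diacid | O=C(O)[C@H]1[C@H](C(=O)O)[C@H](C(=O)OCc2ccccc2)[C@H]1C(=O)OCc1ccccc1
F2 | step 4 | mixed tetraester (danshensu esters on C1 and C2, benzyl esters on C3 and C4) | O=C(O[C@H](Cc1ccc(O[Si](C)(C)C(C)(C)C)c(O[Si](C)(C)C(C)(C)C)c1)C(=O)OC(C)(C)C)[C@H]1[C@H](C(=O)O[C@H](Cc2ccc(O[Si](C)(C)C(C)(C)C)c(O[Si](C)(C)C(C)(C)C)c2)C(=O)OC(C)(C)C)[C@H](C(=O)OCc2ccccc2)[C@H]1C(=O)OCc1ccccc1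
F3 | step 8 | C3/C4 bis[4-(trimethylsilyloxy)cyclohexa-1,4-dien-1-yl] compound | O=C(O[C@H](Cc1ccc(O[Si](C)(C)C(C)(C)C)c(O[Si](C)(C)C(C)(C)C)c1)C(=O)OC(C)(C)C)[C@H]1[C@H](C(=O)O[C@H](Cc2ccc(O[Si](C)(C)C(C)(C)C)c(O[Si](C)(C)C(C)(C)C)c2)C(=O)OC(C)(C)C)[C@H](C2=CCC(O[Si](C)(C)C)=CC2)[C@H]1C1=CCC(O[Si](C)(C)C)=CC1
F4 | step 8 | C3/C4 bis[4-(trimethylsilyloxy)phenyl] compound | O=C(O[C@H](Cc1ccc(O[Si](C)(C)C(C)(C)C)c(O[Si](C)(C)C(C)(C)C)c1)C(=O)OC(C)(C)C)[C@H]1[C@H](C(=O)O[C@H](Cc2ccc(O[Si](C)(C)C(C)(C)C)c(O[Si](C)(C)C(C)(C)C)c2)C(=O)OC(C)(C)C)[C@H](c2ccc(O[Si](C)(C)C)cc2)[C@H]1c1ccc(O[Si](C)(C)C)cc1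
F5 | step 8 | C3/C4 bis(4-hydroxyphenyl) compound | O=C(O[C@H](Cc1ccc(O[Si](C)(C)C(C)(C)C)c(O[Si](C)(C)C(C)(C)C)c1)C(=O)OC(C)(C)C)[C@H]1[C@H](C(=O)O[C@H](Cc2ccc(O[Si](C)(C)C(C)(C)C)c(O[Si](C)(C)C(C)(C)C)c2)C(=O)OC(C)(C)C)[C@H](c2ccc(O)cc2)[C@H]1c1ccc(O)cc1
F6 | step 8 | C3/C4 bis(3,4-dioxocyclohexa-1,5-dien-1-yl) compound (bis-o-quinone) | O=C(O[C@H](Cc1ccc(O[Si](C)(C)C(C)(C)C)c(O[Si](C)(C)C(C)(C)C)c1)C(=O)OC(C)(C)C)[C@H]1[C@H](C(=O)O[C@H](Cc2ccc(O[Si](C)(C)C(C)(C)C)c(O[Si](C)(C)C(C)(C)C)c2)C(=O)OC(C)(C)C)[C@H](C2=CC(=O)C(=O)C=C2)[C@H]1C1=CC(=O)C(=O)C=C1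
F7 | step 8 | C3/C4 bis(3,4-dihydroxyphenyl) compound with protected danshensu parts | O=C(O[C@H](Cc1ccc(O[Si](C)(C)C(C)(C)C)c(O[Si](C)(C)C(C)(C)C)c1)C(=O)OC(C)(C)C)[C@H]1[C@H](C(=O)O[C@H](Cc2ccc(O[Si](C)(C)C(C)(C)C)c(O[Si](C)(C)C(C)(C)C)c2)C(=O)OC(C)(C)C)[C@H](c2ccc(O)c(O)c2)[C@H]1c1ccc(O)c(O)c1
F8 | step 7 | C3/C4 bis[(Z)-2-iodoethenyl] compound | O=C(O[C@H](Cc1ccc(O[Si](C)(C)C(C)(C)C)c(O[Si](C)(C)C(C)(C)C)c1)C(=O)OC(C)(C)C)[C@H]1[C@H](C(=O)O[C@H](Cc2ccc(O[Si](C)(C)C(C)(C)C)c(O[Si](C)(C)C(C)(C)C)c2)C(=O)OC(C)(C)C)[C@H](/C=C\I)[C@H]1/C=C\I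
F9 | step 7 | C3/C4 dialkyne with four free phenols (tert-butyl esters intact) | O=C(O[C@H](Cc1ccc(O)c(O)c1)C(=O)OC(C)(C)C)[C@H]1[C@H](C(=O)O[C@H](Cc2ccc(O)c(O)c2)C(=O)OC(C)(C)C)[C@H](C#C)[C@H]1C#C
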